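## Retrosynthetic overview

- The plan rests on the C11–C12(Me) oxirane carbons that sit next to the C13 carbinol in the 14-membered carbocycle. They are traced back to a C11≡C12 cycloalkyne with a propargylic 13-hydroxyl (13R, inverted at the end).
- Backwards: lactone C16(=O)–O ⇒ oxidative lactonisation of the C2/C16 diol; 13-OAc ⇒ Mitsunobu inversion; oxirane ⇒ hydroxyl-guided epoxidation; C12–CH3 ⇒ trans-hydrostannation and methyl Stille coupling; C11≡C12 ⇒ ring-closing alkyne metathesis; C1–C2 ⇒ anti-selective catalytic allylboration.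
- Fragments: enal 9 (C2–C11, from geraniol) and (Z)-allylboronate 22 (C12–C17, C13 set by catalytic propargylation of but-2-ynal).
- Ring order: 14-membered carbocycle (step 18), oxirane (step 22), α-methylene-γ-lactone (step 25).

Key step: step 18

Remarks on the chemistry:
- Atom numbers used for all intermediates: C1 is the ring-fusion CH and C2 the lactone O–CH; C4 and C8 carry the alkene methyls; C11/C12 carry the oxirane (methyl on C12); C13 carries the acetoxy group and C14 is the CH2 next to C1; C15 is the α-methylene carbon, C16 the lactone carbonyl, C17 the exocyclic CH2.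
- Assumptions: but-2-ynal stores poorly and is therefore made fresh (step 8). Metal alkoxides that are only protonated on work-up and catalyst-bound species are not numbered.
- (R)-TRIP is (R)-3,3′-bis(2,4,6-triisopropylphenyl)-1,1′-binaphthyl-2,2′-diyl hydrogen phosphate; Bpin is the pinacol boronate.

## Route

**Fragment A (C2–C11)**

Step 1
Reactants: 1 geraniol
Product: 2 geranyl tert-butyldimethylsilyl ether
Conditions: TBSCl, imidazole, CH2Cl2, 0 °C to rt
Reagents that add atoms: tert-butyldimethylsilyl chloride, CC(C)(C)[Si](C)(C)Cl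
Why: Imidazole-assisted O-silylation masks the C2 oxygen as an ether that tolerates the organolithium chemistry of step 4.

Step 2
Reactants: 2 geranyl tert-butyldimethylsilyl ether
Product: 3 (2E,6E)-8-[(tert-butyldimethylsilyl)oxy]-2,6-dimethylocta-2,6-dien-1-ol
Conditions: SeO2 (cat.), t-BuOOH, salicylic acid (cat.), CH2Cl2, rt
Reagents that add atoms: tert-butyl hydroperoxide, CC(C)(C)OO (terminal oxidant; the oxygen is relayed through SeO2, O=[Se]=O)
Why: Catalytic SeO2 allylic oxidation (ene reaction, then [2,3]-sigmatropic shift) attacks the more electron-rich terminal alkene at its (E)-methyl group, so the future C9 is hydroxylated and C7=C8 is fixed as E.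

Step 3
Reactants: 3 (2E,6E)-8-[(tert-butyldimethylsilyl)oxy]-2,6-dimethylocta-2,6-dien-1-ol
Product: 4 {[(2E,6E)-8-bromo-3,7-dimethylocta-2,6-dien-1-yl]oxy}(tert-butyl)dimethylsilane
Conditions: CBr4, PPh3, CH2Cl2, 0 °C
Reagents that add atoms: carbon tetrabromide, BrC(Br)(Br)Br
Why: The Appel reaction turns the primary allylic alcohol into the bromide by SN2 on the alkoxyphosphonium ion, without allylic transposition.

Step 4
Reactants: 4 {[(2E,6E)-8-bromo-3,7-dimethylocta-2,6-dien-1-yl]oxy}(tert-butyl)dimethylsilane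
Product: 5 tert-butyl{[(2E,6E)-3,7-dimethyl-11-(trimethylsilyl)undeca-2,6-dien-10-yn-1-yl]oxy}dimethylsilane
Conditions: MeC≡CSiMe3, n-BuLi, THF, −78 to −20 °C; then 4, −78 to 0 °C
Reagents that add atoms: 1-(trimethylsilyl)propyne, CC#C[Si](C)(C)C
Why: The propargyllithium made by deprotonating the silylpropyne displaces the primary allylic bromide by SN2; the silyl group keeps attack at the propargylic carbon (alkyne, not allene), forming C9–C10.

Step 5
Reactants: 5 tert-butyl{[(2E,6E)-3,7-dimethyl-11-(trimethylsilyl)undeca-2,6-dien-10-yn-1-yl]oxy}dimethylsilane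
Product: 6 (2E,6E)-3,7-dimethylundeca-2,6-dien-10-yn-1-ol
Conditions: Bu4NF, THF, 0 °C to rt
Reagents that add atoms: none
Why: Fluoride cleaves both the O–Si and the alkynyl C–Si bond (strong Si–F bond), giving the terminal alkyne and the free allylic alcohol in one operation.

Step 6
Reactants: 6 (2E,6E)-3,7-dimethylundeca-2,6-dien-10-yn-1-ol
Product: 8 (2E,6E)-3,7-dimethyldodeca-2,6-dien-10-yn-1-ol, via dilithium alkoxide acetylide 7 (not isolated)
Conditions: n-BuLi (2.1 equiv), THF, −78 to −20 °C; MeI (1.05 equiv), −78 °C to rt; aq NH4Cl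
Reagents that add atoms: iodomethane, CI
Why: Double deprotonation gives the alkoxide/acetylide dianion, whose carbon end is far more nucleophilic toward MeI in THF than the lithium alkoxide, so one equivalent caps the alkyne (acetylide SN2 alkylation).

Step 7
Reactants: 8 (2E,6E)-3,7-dimethyldodeca-2,6-dien-10-yn-1-ol
Product: 9 (2E,6E)-3,7-dimethyldodeca-2,6-dien-10-ynal (fragment A)
Conditions: MnO2, CH2Cl2, rt
Reagents that add atoms: none
Why: MnO2 oxidises the allylic alcohol selectively to the enal without isomerising the C3=C4 double bond.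

**Fragment B (C12–C17)**

Step 8
Reactants: 10 but-2-yn-1-ol
Product: 11 but-2-ynal
Conditions: MnO2, CH2Cl2, rt; filtered, exchanged into toluene and used at once
Reagents that add atoms: none
Why: MnO2 oxidation of the propargylic alcohol gives the ynal, which is kept in solution because it is volatile and polymerises on storage.

Step 9
Reactants: 11 but-2-ynal
Product: 13 (4R)-hepta-1,5-diyn-4-ol, via pinacol borate ester 12 (not isolated)
Conditions: allenyl-Bpin, (R)-TRIP (5 mol%), 4 Å MS, toluene, −20 to 0 °C; aq NaHCO3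
Reagents that add atoms: allenylboronic acid pinacol ester, C=C=CB1OC(C)(C)C(C)(C)O1
Why: Chiral phosphoric acid-catalysed propargylation: the allenylboronate adds through a closed six-membered transition state (SE2′) and the catalyst, hydrogen-bonded to a boronate oxygen and the formyl hydrogen, is expected to expose the Re face, which sets C13 as R.

Step 10
Reactants: 13 (4R)-hepta-1,5-diyn-4-ol
Product: 14 triethyl{[(4R)-hepta-1,5-diyn-4-yl]oxy}silane
Conditions: Et3SiCl, imidazole, CH2Cl2, 0 °C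
Reagents that add atoms: chlorotriethylsilane, CC[Si](CC)(CC)Cl
Why: O-silylation gives the triethylsilyl ether, the one silyl group that can later be removed in the presence of tert-butyldimethylsilyl ethers.

Step 11
Reactants: 14 triethyl{[(4R)-hepta-1,5-diyn-4-yl]oxy}silane
Product: 16 methyl (5R)-5-[(triethylsilyl)oxy]octa-2,6-diynoate, via lithium acetylide 15 (not isolated)
Conditions: n-BuLi, THF, −78 °C; ClCO2Me, −78 to 0 °C
Reagents that add atoms: methyl chloroformate, COC(=O)Cl
Why: Deprotonation of the only terminal alkyne and C-acylation of the acetylide installs C16 as an ester carbon and activates the C1≡C15 alkyne for the next step.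

Step 12
Reactants: 16 methyl (5R)-5-[(triethylsilyl)oxy]octa-2,6-diynoate
Product: 17 methyl (2E,5R)-2-(tributylstannyl)-5-[(triethylsilyl)oxy]oct-2-en-6-ynoate
Conditions: Bu3SnH (slow addition), Pd(PPh3)4 (2 mol%), THF, 0 °C to rt
Reagents that add atoms: tributyltin hydride, CCCC[SnH](CCCC)CCCC
Why: Zerovalent palladium-catalysed hydrostannation adds Sn–H syn across the electron-poor ynoate with tin at the α-carbon, which places C14 trans to tin and cis to the ester and leaves the unactivated propargylic-ether alkyne alone.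

Step 13
Reactants: 17 methyl (2E,5R)-2-(tributylstannyl)-5-[(triethylsilyl)oxy]oct-2-en-6-ynoate
Product: 18 (2E,5R)-2-(tributylstannyl)-5-[(triethylsilyl)oxy]oct-2-en-6-yn-1-ol
Conditions: i-Bu2AlH (2.2 equiv), CH2Cl2, −78 to −40 °C; aq potassium sodium tartrate
Reagents that add atoms: none
Why: i-Bu2AlH reduces the conjugated ester to the primary allylic alcohol (two hydride transfers through the aldehyde) without touching the alkenylstannane or the alkyne.

Step 14
Reactants: 18 (2E,5R)-2-(tributylstannyl)-5-[(triethylsilyl)oxy]oct-2-en-6-yn-1-ol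
Product: 19 tert-butyldimethyl{[(2E,5R)-2-(tributylstannyl)-5-[(triethylsilyl)oxy]oct-2-en-6-yn-1-yl]oxy}silane
Conditions: TBSCl, imidazole, CH2Cl2, rt
Reagents that add atoms: tert-butyldimethylsilyl chloride, CC(C)(C)[Si](C)(C)Cl
Why: O-silylation protects the C16 oxygen in the form it keeps until step 24.

Step 15
Reactants: 19 tert-butyldimethyl{[(2E,5R)-2-(tributylstannyl)-5-[(triethylsilyl)oxy]oct-2-en-6-yn-1-yl]oxy}silane
Product: 22 2-{(2Z,5R)-2-{[(tert-butyldimethylsilyl)oxy]methyl}-5-[(triethylsilyl)oxy]oct-2-en-6-yn-1-yl}-4,4,5,5-tetramethyl-1,3,2-dioxaborolane (fragment B), via alkenyllithium 20 (not isolated), via chloromethyl borate complex 21 (not isolated)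
Conditions: n-BuLi, THF, −78 °C; ClCH2Bpin, −78 °C to rt
Reagents that add atoms: 2-(chloromethyl)-4,4,5,5-tetramethyl-1,3,2-dioxaborolane, ClCB1OC(C)(C)C(C)(C)O1
Why: Tin–lithium exchange gives the alkenyllithium with retention, the chloromethylboronate captures it as an ate complex, and 1,2-migration with loss of chloride (Matteson-type homologation) gives the allylboronate with C14 trans to CH2B.

**Union, ring closure and end game**

Step 16
Reactants: 9 (2E,6E)-3,7-dimethyldodeca-2,6-dien-10-ynal + 22 allylboronate (fragment B)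
Product: 24 (6E,10E,12S,13R,15R)-13-{3-[(tert-butyldimethylsilyl)oxy]prop-1-en-2-yl}-6,10-dimethyl-15-[(triethylsilyl)oxy]octadeca-6,10-dien-2,16-diyn-12-ol [(1R,2S,13R) in ring numbering], via pinacol borate ester 23 (not isolated)
Conditions: (R)-TRIP (5 mol%), 4 Å MS, toluene, −30 to 0 °C; aq NaHCO3
Reagents that add atoms: none
Why: Chiral phosphoric acid-catalysed allylboration through a closed six-membered chair: C14 is trans to the CH2B carbon (E-crotyl type) and sits equatorial, which gives the anti C1/C2 relationship, while (R)-TRIP is expected to direct the allyl unit to the Re face of the enal, which sets C2 as S and hence C1 as R.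

Step 17
Reactants: 24 seco alcohol
Product: 25 seco-diyne (6E,10E,12S,13R,15R)-12-[(tert-butyldimethylsilyl)oxy]-13-{3-[(tert-butyldimethylsilyl)oxy]prop-1-en-2-yl}-6,10-dimethyl-15-[(triethylsilyl)oxy]octadeca-6,10-dien-2,16-diyne
Conditions: TBSOTf, 2,6-lutidine, CH2Cl2, −78 to 0 °C
Reagents that add atoms: tert-butyldimethylsilyl triflate, CC(C)(C)[Si](C)(C)OS(=O)(=O)C(F)(F)F
Why: The silyl triflate with a hindered base silylates the hindered secondary allylic C2 hydroxyl and leaves the triethylsilyl ether in place.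

Step 18
Reactants: 25 seco-diyne
Product: 26 (1R,2S,3E,7E,13R)-2-[(tert-butyldimethylsilyl)oxy]-1-{3-[(tert-butyldimethylsilyl)oxy]prop-1-en-2-yl}-4,8-dimethyl-13-[(triethylsilyl)oxy]cyclotetradeca-3,7-dien-11-yne (ring numbering of the remarks)
Conditions: 4-MeOC6H4C≡Mo(OSiPh3)3 (5–10 mol%), 5 Å MS, toluene (0.002 M), rt to 60 °C
Reagents that add atoms: none
Why: Ring-closing alkyne metathesis: the molybdenum alkylidyne adds to one methyl-capped alkyne by [2+2] cycloaddition and cycloreverts to load the substrate as a new alkylidyne, which engages the second alkyne through a molybdenacyclobutadiene and releases the cycloalkyne with loss of but-2-yne. The closest known reaction type is macrocyclic ring-closing metathesis of methyl-capped diynes with silanolate-ligated molybdenum alkylidynes. The 14-membered carbocycle is closed head to head at C11≡C12 (endocyclic triple bond, macrocyclisation under high dilution) and no stereocentre is formed. The step needs chemoselectivity for the two alkynes over the three alkenes (two trisubstituted, one 1,1-disubstituted), which the alkylidyne secures because it does not engage C=C bonds. It also needs ring closure to outrun oligomerisation, which dilution and trapping of but-2-yne in the 5 Å sieves secure. A 14-membered ring accommodates the linear C10–C11≡C12–C13 unit, and the fully silylated substrate offers no acidic proton to the silanolate ligands.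

Step 19
Reactants: 26 cycloalkyne
Product: 27 (1R,2S,3E,7E,13R)-2-[(tert-butyldimethylsilyl)oxy]-1-{3-[(tert-butyldimethylsilyl)oxy]prop-1-en-2-yl}-4,8-dimethylcyclotetradeca-3,7-dien-11-yn-13-ol
Conditions: pyridinium p-toluenesulfonate (cat.), MeOH/CH2Cl2, 0 °C
Reagents that add atoms: none
Why: Mild acid-catalysed methanolysis removes the triethylsilyl ether much faster than the bulkier tert-butyldimethylsilyl ethers and frees the C13 hydroxyl as the directing group.

Step 20
Reactants: 27 cyclic propargylic alcohol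
Product: 28 (1R,2S,3E,7E,11Z,13R)-12-(tributylstannyl) cyclotetradeca-3,7,11-trien-13-ol (silyl ethers as in 27; ring carbons C10 and C13 trans)
Conditions: Bu3SnH, [Cp*RuCl]4 (2 mol%), CH2Cl2, rt
Reagents that add atoms: tributyltin hydride, CCCC[SnH](CCCC)CCCC
Why: Ruthenium-catalysed trans-hydrostannation: the propargylic hydroxyl hydrogen-bonds to the chloride ligand and steers tin to the proximal carbon C12 while hydrogen is delivered anti to C11, so C10 and C13 end up trans and the alkenes are not touched.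

Step 21
Reactants: 28 alkenylstannane
Product: 29 (1R,2S,3E,7E,11E,13R)-4,8,12-trimethyl cyclotetradeca-3,7,11-trien-13-ol (silyl ethers as in 27)
Conditions: MeI, Pd(PPh3)4 (10 mol%), Cu(O2C-2-C4H3S) (copper thiophene-2-carboxylate), [Bu4N][Ph2PO2], DMF, rt
Reagents that add atoms: iodomethane, CI
Why: Copper-assisted Stille methylation: stereoretentive tin-to-copper-to-palladium transmetalation and reductive elimination put the methyl on C12 with the alkene geometry kept, while the phosphinate removes the tin residue and suppresses protodestannation.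

Step 22
Reactants: 29 allylic alcohol
Product: 30 (1R,2S,3E,7E,11R,12R,13R)-11,12-epoxy-4,8,12-trimethyl cyclotetradeca-3,7-dien-13-ol (silyl ethers as in 27; C12 has the spatial arrangement of the target)
Conditions: Ti(OiPr)4 (20 mol%), D-(−)-diisopropyl tartrate (24 mol%), t-BuOOH, 4 Å MS, CH2Cl2, −20 °C
Reagents that add atoms: tert-butyl hydroperoxide, CC(C)(C)OO
Why: Sharpless asymmetric epoxidation in the matched sense: the titanium tartrate binds the C13 alkoxide and delivers oxygen to the C11=C12 face that both the (S,S)-tartrate and the (13R) carbinol favour (erythro product, carbinol hydrogen eclipsing the C12 methyl), which sets C11 and C12; only the alkene of the free allylic alcohol reacts.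

Step 23
Reactants: 30 epoxy alcohol
Product: 32 (1R,2S,3E,7E,11R,12S,13S)-13-acetoxy-11,12-epoxy-4,8,12-trimethyl cyclotetradeca-3,7-diene (silyl ethers as in 27), via alkoxyphosphonium acetate 31 (not isolated)
Conditions: PPh3, DIAD, AcOH, toluene, 0 °C to rt
Reagents that add atoms: acetic acid, CC(=O)O
Why: Mitsunobu reaction: acetate displaces the C13 alkoxyphosphonium ion by SN2 with inversion, turning (13R) into the (13S) acetate of the target with the oxirane untouched.

Step 24
Reactants: 32 epoxy acetate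
Product: 33 (1R,2S,3E,7E,11R,12S,13S)-13-acetoxy-11,12-epoxy-1-(3-hydroxyprop-1-en-2-yl)-4,8,12-trimethylcyclotetradeca-3,7-dien-2-ol
Conditions: HF·pyridine, pyridine, THF, 0 °C to rt
Reagents that add atoms: none
Why: Buffered fluoride cleaves both Si–O bonds (strong Si–F bond) under conditions that spare the acetate and the trisubstituted oxirane.

Step 25
Reactants: 33 diol
Product: 36 target CNP0146076.5 [(1R,2S,3E,7E,11R,12S,13S)-13-acetoxy-11,12-epoxy α-methylene-γ-lactone], via hydroxy enal 34 (not isolated), via lactol 35 (not isolated)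
Conditions: TEMPO (10 mol%), PhI(OAc)2 (2.5 equiv), CH2Cl2, rt
Reagents that add atoms: none
Why: TEMPO/PhI(OAc)2 oxidative lactonisation: the oxoammonium ion oxidises the primary allylic C16 alcohol in preference to the secondary one, the C2 hydroxyl closes onto the enal as a five-membered lactol, and a second oxidation gives the α-methylene-γ-butyrolactone.

## Compound list

1 | geraniol, (2E)-3,7-dimethylocta-2,6-dien-1-ol | CC(C)=CCC/C(C)=C/CO | starting material
2 | geranyl tert-butyldimethylsilyl ether | CC(C)=CCC/C(C)=C/CO[Si](C)(C)C(C)(C)C | intermediate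
3 | (2E,6E)-8-[(tert-butyldimethylsilyl)oxy]-2,6-dimethylocta-2,6-dien-1-ol | OC/C(C)=C/CC/C(C)=C/CO[Si](C)(C)C(C)(C)C | intermediate
4 | {[(2E,6E)-8-bromo-3,7-dimethylocta-2,6-dien-1-yl]oxy}(tert-butyl)dimethylsilane | BrC/C(C)=C/CC/C(C)=C/CO[Si](C)(C)C(C)(C)C | intermediate
5 | tert-butyl{[(2E,6E)-3,7-dimethyl-11-(trimethylsilyl)undeca-2,6-dien-10-yn-1-yl]oxy}dimethylsilane | C[Si](C)(C)C#CCC/C(C)=C/CC/C(C)=C/CO[Si](C)(C)C(C)(C)C | intermediate
6 | (2E,6E)-3,7-dimethylundeca-2,6-dien-10-yn-1-ol | C#CCC/C(C)=C/CC/C(C)=C/CO | intermediate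
7 | dilithium alkoxide acetylide of 6 | [Li]C#CCC/C(C)=C/CC/C(C)=C/CO[Li] | intermediate (not isolated)
8 | (2E,6E)-3,7-dimethyldodeca-2,6-dien-10-yn-1-ol | CC#CCC/C(C)=C/CC/C(C)=C/CO | intermediate
9 | (2E,6E)-3,7-dimethyldodeca-2,6-dien-10-ynal, fragment A | CC#CCC/C(C)=C/CC/C(C)=C/C=O | intermediate
10 | but-2-yn-1-ol | CC#CCO | starting material
11 | but-2-ynal | CC#CC=O | intermediate
12 | 2-{[(4R)-hepta-1,5-diyn-4-yl]oxy}-4,4,5,5-tetramethyl-1,3,2-dioxaborolane | CC#C[C@H](OB1OC(C)(C)C(C)(C)O1)CC#C | intermediate (not isolated)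
13 | (4R)-hepta-1,5-diyn-4-ol | CC#C[C@H](O)CC#C | intermediate
14 | triethyl{[(4R)-hepta-1,5-diyn-4-yl]oxy}silane | CC#C[C@H](O[Si](CC)(CC)CC)CC#C | intermediate
15 | lithium acetylide of 14 | CC#C[C@H](O[Si](CC)(CC)CC)CC#C[Li] | intermediate (not isolated)
16 | methyl (5R)-5-[(triethylsilyl)oxy]octa-2,6-diynoate | CC#C[C@H](O[Si](CC)(CC)CC)CC#CC(=O)OC | intermediate
17 | methyl (2E,5R)-2-(tributylstannyl)-5-[(triethylsilyl)oxy]oct-2-en-6-ynoate | CC#C[C@H](O[Si](CC)(CC)CC)C/C=C(\C(=O)OC)[Sn](CCCC)(CCCC)CCCC | intermediate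
18 | (2E,5R)-2-(tributylstannyl)-5-[(triethylsilyl)oxy]oct-2-en-6-yn-1-ol | CC#C[C@H](O[Si](CC)(CC)CC)C/C=C(\CO)[Sn](CCCC)(CCCC)CCCC | intermediate
19 | tert-butyldimethylsilyl ether of 18 | CC#C[C@H](O[Si](CC)(CC)CC)C/C=C(\CO[Si](C)(C)C(C)(C)C)[Sn](CCCC)(CCCC)CCCC | intermediate
20 | alkenyllithium from 19 (lithium in place of tin, geometry kept) | CC#C[C@H](O[Si](CC)(CC)CC)C/C=C(\CO[Si](C)(C)C(C)(C)C)[Li] | intermediate (not isolated)
21 | lithium alkenyl(chloromethyl)pinacolatoborate | [Li+].CC#C[C@H](O[Si](CC)(CC)CC)C/C=C(\CO[Si](C)(C)C(C)(C)C)[B-]1(CCl)OC(C)(C)C(C)(C)O1 | intermediate (not isolated)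
22 | 2-{(2Z,5R)-2-{[(tert-butyldimethylsilyl)oxy]methyl}-5-[(triethylsilyl)oxy]oct-2-en-6-yn-1-yl}-4,4,5,5-tetramethyl-1,3,2-dioxaborolane, fragment B | CC#C[C@H](O[Si](CC)(CC)CC)C/C=C(\CO[Si](C)(C)C(C)(C)C)CB1OC(C)(C)C(C)(C)O1 | intermediate
23 | pinacol borate ester of 24 (O-boryl at C2) | CC#C[C@H](O[Si](CC)(CC)CC)C[C@H](C(=C)CO[Si](C)(C)C(C)(C)C)[C@@H](OB1OC(C)(C)C(C)(C)O1)/C=C(\C)CC/C=C(\C)CCC#CC | intermediate (not isolated)
24 | (6E,10E,12S,13R,15R)-13-{3-[(tert-butyldimethylsilyl)oxy]prop-1-en-2-yl}-6,10-dimethyl-15-[(triethylsilyl)oxy]octadeca-6,10-dien-2,16-diyn-12-ol; (1R,2S,13R) in ring numbering | CC#C[C@H](O[Si](CC)(CC)CC)C[C@H](C(=C)CO[Si](C)(C)C(C)(C)C)[C@@H](O)/C=C(\C)CC/C=C(\C)CCC#CC | intermediate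
25 | seco-diyne, 12-O-tert-butyldimethylsilyl ether of 24; (1R,2S,13R) | CC#C[C@H](O[Si](CC)(CC)CC)C[C@H](C(=C)CO[Si](C)(C)C(C)(C)C)[C@@H](O[Si](C)(C)C(C)(C)C)/C=C(\C)CC/C=C(\C)CCC#CC | intermediate
26 | (1R,2S,3E,7E,13R)-2-(TBS-oxy)-1-[3-(TBS-oxy)prop-1-en-2-yl]-4,8-dimethyl-13-(triethylsilyloxy)cyclotetradeca-3,7-dien-11-yne | C1#C[C@H](O[Si](CC)(CC)CC)C[C@H](C(=C)CO[Si](C)(C)C(C)(C)C)[C@@H](O[Si](C)(C)C(C)(C)C)/C=C(\C)CC/C=C(\C)CC1 | intermediate
27 | (1R,2S,3E,7E,13R)-2-(TBS-oxy)-1-[3-(TBS-oxy)prop-1-en-2-yl]-4,8-dimethylcyclotetradeca-3,7-dien-11-yn-13-ol | C1#C[C@H](O)C[C@H](C(=C)CO[Si](C)(C)C(C)(C)C)[C@@H](O[Si](C)(C)C(C)(C)C)/C=C(\C)CC/C=C(\C)CC1 | intermediate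
28 | (1R,2S,3E,7E,11Z,13R)-12-(tributylstannyl) trien-13-ol, C10 and C13 trans on the ring | C1/C=C(\[Sn](CCCC)(CCCC)CCCC)[C@H](O)C[C@H](C(=C)CO[Si](C)(C)C(C)(C)C)[C@@H](O[Si](C)(C)C(C)(C)C)/C=C(\C)CC/C=C(\C)C1 | intermediate
29 | (1R,2S,3E,7E,11E,13R)-2-(TBS-oxy)-1-[3-(TBS-oxy)prop-1-en-2-yl]-4,8,12-trimethylcyclotetradeca-3,7,11-trien-13-ol | C1/C=C(\C)[C@H](O)C[C@H](C(=C)CO[Si](C)(C)C(C)(C)C)[C@@H](O[Si](C)(C)C(C)(C)C)/C=C(\C)CC/C=C(\C)C1 | intermediate
30 | (1R,2S,3E,7E,11R,12R,13R)-11,12-epoxy alcohol (the C12 descriptor differs from the target only through the priority rules) | C1[C@H]2O[C@]2(C)[C@H](O)C[C@H](C(=C)CO[Si](C)(C)C(C)(C)C)[C@@H](O[Si](C)(C)C(C)(C)C)/C=C(\C)CC/C=C(\C)C1 | intermediate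
31 | C13 alkoxy(triphenyl)phosphonium acetate of 30 (configuration of 30) | C1[C@H]2O[C@]2(C)[C@H](O[P+](c3ccccc3)(c3ccccc3)c3ccccc3)C[C@H](C(=C)CO[Si](C)(C)C(C)(C)C)[C@@H](O[Si](C)(C)C(C)(C)C)/C=C(\C)CC/C=C(\C)C1.CC(=O)[O-] | intermediate (not isolated)
32 | (1R,2S,3E,7E,11R,12S,13S)-13-acetoxy-11,12-epoxide, C2 and C16 oxygens as TBS ethers | C1[C@H]2O[C@]2(C)[C@@H](OC(C)=O)C[C@H](C(=C)CO[Si](C)(C)C(C)(C)C)[C@@H](O[Si](C)(C)C(C)(C)C)/C=C(\C)CC/C=C(\C)C1 | intermediate
33 | (1R,2S,3E,7E,11R,12S,13S)-13-acetoxy-11,12-epoxy-1-(3-hydroxyprop-1-en-2-yl)-4,8,12-trimethylcyclotetradeca-3,7-dien-2-ol | C1[C@H]2O[C@]2(C)[C@@H](OC(C)=O)C[C@H](C(=C)CO)[C@@H](O)/C=C(\C)CC/C=C(\C)C1 | intermediate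
34 | hydroxy enal (C16 aldehyde, C2 hydroxyl free) | C1[C@H]2O[C@]2(C)[C@@H](OC(C)=O)C[C@H](C(=C)C=O)[C@@H](O)/C=C(\C)CC/C=C(\C)C1 | intermediate (not isolated)
35 | lactol (C16 hemiacetal, both anomers) | C=C1C(O)O[C@H]2/C=C(\C)CC/C=C(\C)CC[C@H]3O[C@]3(C)[C@@H](OC(C)=O)C[C@H]12 | intermediate (not isolated)
36 | CNP0146076.5, (1R,2S,3E,7E,11R,12S,13S) | C=C1C(=O)O[C@H]2/C=C(\C)CC/C=C(\C)CC[C@H]3O[C@]3(C)[C@@H](OC(C)=O)C[C@H]12 | target

## Step count and risks

Total: 25 steps. Longest linear sequence: 18 steps (steps 8–25); the fragment A branch (steps 1–7) joins at step 16.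

**Step 18 (ring-closing alkyne metathesis).** Intermolecular metathesis may outrun ring closure and give oligomers, or the alkylidyne may turn over too slowly at the alkyne that carries the bulky propargylic silyloxy group. The fallback closes the ring at C12–C13 by an intramolecular Nozaki–Hiyama–Kishi coupling. It sets out from alcohol 8 and commercial 4,4-diethoxybut-1-yne and comes back at allylic alcohol 29, so steps 19–21 fall away.
- Hydrozirconation of 8 with excess Cp2Zr(H)Cl (THF, 50 °C; zirconium settles on the methyl-bearing alkyne carbon) and iodinolysis should give (2E,6E,10E)-11-iodo-3,7-dimethyldodeca-2,6,10-trien-1-ol F1. MnO2 oxidises it to the iodo enal F2.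
- 4,4-Diethoxybut-1-yne is taken through the operations of steps 11–15: methyl 5,5-diethoxypent-2-ynoate F3, the α-stannyl enoate F4, the stannyl allylic alcohol F5, its silyl ether F6 and the (Z)-allylboronate F7.
- Allylboration of F2 with F7 under the conditions of step 16 gives the anti homoallylic alcohol F8, which TBSOTf/2,6-lutidine converts into the bis-silyl ether F9. The acetal is opened with Et3SiOTf/2,6-lutidine and then water to the C13 aldehyde F10.
- CrCl2 with catalytic NiCl2 (DMSO/THF, high dilution) inserts into the C12–I bond and adds the alkenyl unit to the aldehyde. This gives 29 together with its C13 epimer F11.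
- The mixture is oxidised with Dess–Martin periodinane to the enone F12, and Corey–Bakshi–Shibata reduction ((S)-oxazaborolidine, BH3·SMe2) returns 29.

**Step 16 (catalytic allylboration).** Addition to the β,β-disubstituted enal may be slow and the catalyst may control the aldehyde face incompletely, which would erode the C1/C2 configuration relative to C13. The fallback moves the stereocontrol into the reagent. It sets out from stannane 19 and comes back at 24.
- Tin–lithium exchange of 19 and trapping with ClCH2B(OiPr)2 gives the diisopropyl allylboronate F13.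
- Exchange with diisopropyl (S,S)-tartrate gives the tartrate allylboronate F14, the ester expected to shield the Si face.
- F14 adds to enal 9 (toluene, 4 Å MS, −78 °C) through the same chair transition state. Because C13 is fixed, any facial leakage appears as a diastereomer that chromatography removes.

**Step 23 (Mitsunobu inversion).** Substitution at the carbinol flanked by the fully substituted oxirane carbon may be slow, so elimination or substitution with retention could compete. The fallback separates activation from displacement. It sets out from 30 and comes back at 32.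
- ClCH2SO2Cl/pyridine converts 30 into the chloromethanesulfonate F15.
- CsOAc with 18-crown-6 in toluene at 80 °C displaces the sulfonate with inversion to give 32.

## Further compounds

F1 | step 18 | (2E,6E,10E)-11-iodo-3,7-dimethyldodeca-2,6,10-trien-1-ol | C/C(I)=C\CC/C(C)=C/CC/C(C)=C/CO
F2 | step 18 | (2E,6E,10E)-11-iodo-3,7-dimethyldodeca-2,6,10-trienal | C/C(I)=C\CC/C(C)=C/CC/C(C)=C/C=O
F3 | step 18 | methyl 5,5-diethoxypent-2-ynoate | CCOC(OCC)CC#CC(=O)OC
F4 | step 18 | methyl (2E)-5,5-diethoxy-2-(tributylstannyl)pent-2-enoate | CCOC(OCC)C/C=C(\C(=O)OC)[Sn](CCCC)(CCCC)CCCC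
F5 | step 18 | (2E)-5,5-diethoxy-2-(tributylstannyl)pent-2-en-1-ol | CCOC(OCC)C/C=C(\CO)[Sn](CCCC)(CCCC)CCCC
F6 | step 18 | tert-butyldimethylsilyl ether of F5 | CCOC(OCC)C/C=C(\CO[Si](C)(C)C(C)(C)C)[Sn](CCCC)(CCCC)CCCC
F7 | step 18 | 2-[(2Z)-2-{[(tert-butyldimethylsilyl)oxy]methyl}-5,5-diethoxypent-2-en-1-yl]-4,4,5,5-tetramethyl-1,3,2-dioxaborolane | CCOC(OCC)C/C=C(\CO[Si](C)(C)C(C)(C)C)CB1OC(C)(C)C(C)(C)O1
F8 | step 18 | anti homoallylic alcohol (1R,2S) with C13 diethyl acetal and C12 alkenyl iodide | C/C(I)=C\CC/C(C)=C/CC/C(C)=C/[C@H](O)[C@H](CC(OCC)OCC)C(=C)CO[Si](C)(C)C(C)(C)C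
F9 | step 18 | C2-O-tert-butyldimethylsilyl ether of F8 | C/C(I)=C\CC/C(C)=C/CC/C(C)=C/[C@H](O[Si](C)(C)C(C)(C)C)[C@H](CC(OCC)OCC)C(=C)CO[Si](C)(C)C(C)(C)C
F10 | step 18 | C13 aldehyde from F9 | C/C(I)=C\CC/C(C)=C/CC/C(C)=C/[C@H](O[Si](C)(C)C(C)(C)C)[C@H](CC=O)C(=C)CO[Si](C)(C)C(C)(C)C
F11 | step 18 | (13S) epimer of 29 | C1/C=C(\C)[C@@H](O)C[C@H](C(=C)CO[Si](C)(C)C(C)(C)C)[C@@H](O[Si](C)(C)C(C)(C)C)/C=C(\C)CC/C=C(\C)C1
F12 | step 18 | 13-ketone (macrocyclic enone) from 29 and F11 | C1/C=C(\C)C(=O)C[C@H](C(=C)CO[Si](C)(C)C(C)(C)C)[C@@H](O[Si](C)(C)C(C)(C)C)/C=C(\C)CC/C=C(\C)C1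
F13 | step 16 | diisopropyl (2Z,5R)-allylboronate, the B(OiPr)2 analogue of 22 | CC#C[C@H](O[Si](CC)(CC)CC)C/C=C(\CO[Si](C)(C)C(C)(C)C)CB(OC(C)C)OC(C)C
F14 | step 16 | (4S,5S)-diisopropyl tartrate ester of the allylboronic acid | CC#C[C@H](O[Si](CC)(CC)CC)C/C=C(\CO[Si](C)(C)C(C)(C)C)CB1O[C@H](C(=O)OC(C)C)[C@@H](C(=O)OC(C)C)O1
F15 | step 23 | C13 chloromethanesulfonate of 30 | C1[C@H]2O[C@]2(C)[C@H](OS(=O)(=O)CCl)C[C@H](C(=C)CO[Si](C)(C)C(C)(C)C)[C@@H](O[Si](C)(C)C(C)(C)C)/C=C(\C)CC/C=C(\C)C1
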